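The tetrahydropyran (O1, C2–C6) is cut at C4–C5, C3–C4 and O1–C2. Its C4 is a bare methylene between C3 and C5, so it is taken from formaldehyde; O1–C6–C5 with the carbinol carbon is an aroylacetaldehyde, and the cis C2(aryl)/C3 pair is a (Z)-styrene. One acid-catalysed three-component operation (Knoevenagel condensation, then inverse-demand oxa-Diels–Alder addition) should assemble the dihydropyran with C2 and C3 both set. The styrene partner carries its C3 side chain as a 1-phenyltetrazolyl sulfone, so that the (E)-styryl arm follows later by one Julia–Kocienski olefination; all phenols are silyl ethers.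

Key step: step 8

Assumption: ring numbering is O1, C2 (aryl), C3 (side chain), C4 (CH2), C5 (carbinol-bearing), C6 (OCH2). The phenols are carried as triisopropylsilyl ethers (tert-butyldimethylsilyl on the last arene), and the terminus of the C3 side chain is a 1-phenyl-1H-tetrazol-5-yl sulfone, which is a spectator group in the key step. Compound 3 is drawn as the keto aldehyde although it exists as its hydrogen-bonded enol.

Step 1
Reactants: 1 4'-hydroxyacetophenone
Product: 2 1-[4-(triisopropylsilyloxy)phenyl]ethan-1-one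
Conditions: TIPSCl, imidazole, DMF, rt
Reagents that add atoms: triisopropylsilyl chloride, CC(C)[Si](Cl)(C(C)C)C(C)C
Why: Imidazole-promoted O-silylation of a phenol, with the bulky triisopropylsilyl group chosen because it should resist the ethoxide of step 2, the strong acid of step 8 and the amide base of step 11.

Step 2
Reactants: 2 1-[4-(triisopropylsilyloxy)phenyl]ethan-1-one
Product: 3 3-oxo-3-[4-(triisopropylsilyloxy)phenyl]propanal
Conditions: NaH, HCO2Et, THF, 0 °C to rt; then AcOH, H2O, 0 °C
Reagents that add atoms: ethyl formate, CCOC=O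
Why: Crossed Claisen formylation of the methyl ketone enolate with non-enolisable ethyl formate is driven by formation of the stabilised sodium enolate of 3, and since free aroylacetaldehydes self-condense, 3 should be stored as that salt and released with acetic acid just before step 8.

Step 3
Reactants: 4 3-butyn-1-ol
Product: 5 5-(but-3-yn-1-ylsulfanyl)-1-phenyl-1H-tetrazole
Conditions: 1-phenyl-1H-tetrazole-5-thiol, PPh3, DIAD, THF, 0 °C to rt
Reagents that add atoms: 1-phenyl-1H-tetrazole-5-thiol, Sc1nnnn1-c1ccccc1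
Why: Mitsunobu thioetherification of an unhindered primary alcohol with an acidic heteroaryl thiol.

Step 4
Reactants: 5 5-(but-3-yn-1-ylsulfanyl)-1-phenyl-1H-tetrazole
Product: 6 5-(but-3-yn-1-ylsulfonyl)-1-phenyl-1H-tetrazole
Conditions: (NH4)6Mo7O24·4H2O (cat.), 30% H2O2, EtOH, 0 °C to rt
Reagents that add atoms: hydrogen peroxide, OO
Why: Molybdate-catalysed peroxide oxidation of a sulfide to the sulfone, which should leave the terminal alkyne untouched.

Step 5
Reactants: 7 4-iodophenol
Product: 8 (4-iodophenoxy)triisopropylsilane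
Conditions: TIPSCl, imidazole, DMF, rt
Reagents that add atoms: triisopropylsilyl chloride, CC(C)[Si](Cl)(C(C)C)C(C)C
Why: Imidazole-promoted O-silylation of a phenol.

Step 6
Reactants: 6 5-(but-3-yn-1-ylsulfonyl)-1-phenyl-1H-tetrazole; 8 (4-iodophenoxy)triisopropylsilane
Product: 9 1-phenyl-5-({4-[4-(triisopropylsilyloxy)phenyl]but-3-yn-1-yl}sulfonyl)-1H-tetrazole
Conditions: Pd(PPh3)2Cl2 (2 mol%), CuI (4 mol%), Et3N, THF, rt
Reagents that add atoms: none
Why: Sonogashira coupling of an aryl iodide with a terminal alkyne at room temperature, where the tertiary amine is too weak a base and nucleophile to attack the heteroaryl sulfone.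

Step 7
Reactants: 9 1-phenyl-5-({4-[4-(triisopropylsilyloxy)phenyl]but-3-yn-1-yl}sulfonyl)-1H-tetrazole
Product: 10 1-phenyl-5-({(3Z)-4-[4-(triisopropylsilyloxy)phenyl]but-3-en-1-yl}sulfonyl)-1H-tetrazole
Conditions: H2 (1 atm), Pd/CaCO3 poisoned with Pb(OAc)2, quinoline, EtOAc, rt
Reagents that add atoms: none
Why: Lindlar-type semihydrogenation delivers both hydrogens to one face of the alkyne on the poisoned surface and should stop at the (Z)-alkene, the sulfone being inert.

Step 8
Reactants: 3 3-oxo-3-[4-(triisopropylsilyloxy)phenyl]propanal; 11 formaldehyde (charged as paraformaldehyde); 10 1-phenyl-5-({(3Z)-4-[4-(triisopropylsilyloxy)phenyl]but-3-en-1-yl}sulfonyl)-1H-tetrazole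
Product: 13 cis-(2R,3R)-5-[4-(triisopropylsilyloxy)benzoyl]-2-[4-(triisopropylsilyloxy)phenyl]-3-[2-(1-phenyl-1H-tetrazol-5-ylsulfonyl)ethyl]-3,4-dihydro-2H-pyran, via 2-aroylacrolein 12 (not isolated)
Conditions: (CH2O)n (1.5 equiv), 3 (1.5 equiv), chiral BINOL-derived N-triflyl imidodiphosphorimidate acid (5 mol%, antipode chosen by screening), 4 Å MS, CHCl3, −20 °C to rt
Reagents that add atoms: none
Why: Proposed new method: the acid should promote aldol addition of the enol of 3 to formaldehyde and loss of water to give the electron-poor 1-oxadiene 12, which the electron-rich (Z)-styrene 10 intercepts in a concerted but asynchronous inverse-demand [4+2] addition, the C3–C4 bond (styrene β-carbon to the methylene) running ahead of the O1–C2 bond (formyl oxygen to the benzylic carbon). The closest known reaction type is the racemic amine- or heat-promoted domino Knoevenagel/hetero-Diels–Alder reaction of 1,3-dicarbonyl compounds with formaldehyde and styrenes, taken together with confined-acid catalysis of other oxa-[4+2] additions; an enantioselective version with a (Z)-styrene has not been shown. The one ring closed, the six-membered dihydropyran, closes in the intermolecular [4+2] addition itself, and because C4 is a methylene and C5 and C6 are sp2, endo or exo approach has no consequence for the relative configuration. The cis relation of C2 and C3 should be carried over from the (Z) geometry by suprafacial addition, and their absolute configuration should come from the chiral anion pocket, which holds the protonated dicarbonyl unit of 12. The step needs the formyl and not the aroyl oxygen in the ring, which the unhindered s-cis formyl–methylene unit and the retained aryl ketone conjugation of the product favour, and it needs the C3–C4/O1–C2 orientation, which the 4-silyloxyphenyl group secures by stabilising positive charge at C2. It also needs the cycloaddition to outrun ionisation to a free benzylic cation, Prins addition of formaldehyde to the styrene and self-condensation of 3, for which low temperature, sieves and the non-nucleophilic sulfone side chain are chosen.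

Step 9
Reactants: 13 cis-(2R,3R)-5-[4-(triisopropylsilyloxy)benzoyl]-2-[4-(triisopropylsilyloxy)phenyl]-3-[2-(1-phenyl-1H-tetrazol-5-ylsulfonyl)ethyl]-3,4-dihydro-2H-pyran
Product: 14 all-cis (2R,3R,5R)-5-[4-(triisopropylsilyloxy)benzoyl]-2-[4-(triisopropylsilyloxy)phenyl]-3-[2-(1-phenyl-1H-tetrazol-5-ylsulfonyl)ethyl]tetrahydro-2H-pyran
Conditions: H2 (1 atm), Pd/C (5%), EtOAc, rt, stopped after one equivalent of H2
Reagents that add atoms: none
Why: Heterogeneous syn-hydrogenation of the C5=C6 bond of a β-alkoxy enone should take place on the ring face opposite the cis C2-aryl and C3-alkyl groups, which places the aroyl group at C5 cis to both (5R), while neutral ethyl acetate and one atmosphere are chosen to spare the aryl ketone, the benzylic C2–O1 bond and the sulfone and to avoid epimerising C5.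

Step 10
Reactants: 14 all-cis (2R,3R,5R)-5-[4-(triisopropylsilyloxy)benzoyl]-2-[4-(triisopropylsilyloxy)phenyl]-3-[2-(1-phenyl-1H-tetrazol-5-ylsulfonyl)ethyl]tetrahydro-2H-pyran
Product: 15 all-cis (2R,3R,5R)-5-{(R)-hydroxy[4-(triisopropylsilyloxy)phenyl]methyl}-2-[4-(triisopropylsilyloxy)phenyl]-3-[2-(1-phenyl-1H-tetrazol-5-ylsulfonyl)ethyl]tetrahydro-2H-pyran
Conditions: 2-methyl-CBS-oxazaborolidine (0.5 equiv, enantiomer giving the (R)-carbinol), BH3·SMe2, THF, −20 °C; then MeOH
Reagents that add atoms: none
Why: Corey–Bakshi–Shibata reduction with the aryl group as the larger ketone substituent should give the (R)-carbinol under reagent control, the sense being set by the catalyst enantiomer chosen, and placing it here removes the β-alkoxy ketone (prone to C5 epimerisation and ring opening by base) before step 11, at a stage where no alkene is present for borane to attack.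

Step 11
Reactants: 15 all-cis (2R,3R,5R)-5-{(R)-hydroxy[4-(triisopropylsilyloxy)phenyl]methyl}-2-[4-(triisopropylsilyloxy)phenyl]-3-[2-(1-phenyl-1H-tetrazol-5-ylsulfonyl)ethyl]tetrahydro-2H-pyran; 16 4-(tert-butyldimethylsilyloxy)benzaldehyde
Product: 17 all-cis (2R,3S,5R)-3-{(2E)-3-[4-(tert-butyldimethylsilyloxy)phenyl]prop-2-en-1-yl}-5-{(R)-hydroxy[4-(triisopropylsilyloxy)phenyl]methyl}-2-[4-(triisopropylsilyloxy)phenyl]tetrahydro-2H-pyran
Conditions: KN(SiMe3)2 (2.3 equiv) added to 15 and 16, DME, −60 °C to rt; then aq NH4Cl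
Reagents that add atoms: none
Why: Julia–Kocienski olefination, in which the first equivalent of base forms the alkoxide and the second the sulfonyl carbanion that adds to the aryl aldehyde, and Smiles rearrangement with loss of SO2 and the tetrazolone should give the (E)-alkene as is usual for 1-phenyltetrazolyl sulfones with aromatic aldehydes; the C3 descriptor changes from R to S only because the side chain loses its sulfur and with it its CIP rank, and any silyl transfer to the alkoxide would be erased in step 12.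

Step 12
Reactants: 17 all-cis (2R,3S,5R)-3-{(2E)-3-[4-(tert-butyldimethylsilyloxy)phenyl]prop-2-en-1-yl}-5-{(R)-hydroxy[4-(triisopropylsilyloxy)phenyl]methyl}-2-[4-(triisopropylsilyloxy)phenyl]tetrahydro-2H-pyran
Product: 18 all-cis (2R,3S,5R)-5-[(R)-hydroxy(4-hydroxyphenyl)methyl]-2-(4-hydroxyphenyl)-3-[(2E)-3-(4-hydroxyphenyl)prop-2-en-1-yl]tetrahydro-2H-pyran (CNP0182155.1)
Conditions: Bu4NF (3.5 equiv), AcOH (3.5 equiv), THF, 0 °C
Reagents that add atoms: none
Why: Fluoride-mediated cleavage of the three aryl silyl ethers, buffered with acetic acid so that the 4-hydroxybenzylic alcohol is not driven towards a quinone methide.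

Compound list
1 | 4'-hydroxyacetophenone | CC(=O)c1ccc(O)cc1 | starting material
2 | 1-[4-(triisopropylsilyloxy)phenyl]ethan-1-one | CC(=O)c1ccc(O[Si](C(C)C)(C(C)C)C(C)C)cc1 | intermediate
3 | 3-oxo-3-[4-(triisopropylsilyloxy)phenyl]propanal | O=CCC(=O)c1ccc(O[Si](C(C)C)(C(C)C)C(C)C)cc1 | intermediate
4 | 3-butyn-1-ol | C#CCCO | starting material
5 | 5-(but-3-yn-1-ylsulfanyl)-1-phenyl-1H-tetrazole | C#CCCSc1nnnn1-c1ccccc1 | intermediate
6 | 5-(but-3-yn-1-ylsulfonyl)-1-phenyl-1H-tetrazole | C#CCCS(=O)(=O)c1nnnn1-c1ccccc1 | intermediate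
7 | 4-iodophenol | Oc1ccc(I)cc1 | starting material
8 | (4-iodophenoxy)triisopropylsilane | CC(C)[Si](Oc1ccc(I)cc1)(C(C)C)C(C)C | intermediate
9 | 1-phenyl-5-({4-[4-(triisopropylsilyloxy)phenyl]but-3-yn-1-yl}sulfonyl)-1H-tetrazole | CC(C)[Si](Oc1ccc(C#CCCS(=O)(=O)c2nnnn2-c2ccccc2)cc1)(C(C)C)C(C)C | intermediate
10 | 1-phenyl-5-({(3Z)-4-[4-(triisopropylsilyloxy)phenyl]but-3-en-1-yl}sulfonyl)-1H-tetrazole | CC(C)[Si](Oc1ccc(/C=C\CCS(=O)(=O)c2nnnn2-c2ccccc2)cc1)(C(C)C)C(C)C | intermediate
11 | formaldehyde | C=O | starting material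
12 | 2-[4-(triisopropylsilyloxy)benzoyl]prop-2-enal | C=C(C=O)C(=O)c1ccc(O[Si](C(C)C)(C(C)C)C(C)C)cc1 | intermediate (not isolated)
13 | cis-(2R,3R)-5-[4-(triisopropylsilyloxy)benzoyl]-2-[4-(triisopropylsilyloxy)phenyl]-3-[2-(1-phenyl-1H-tetrazol-5-ylsulfonyl)ethyl]-3,4-dihydro-2H-pyran | O=C(c1ccc(O[Si](C(C)C)(C(C)C)C(C)C)cc1)C1=CO[C@@H](c2ccc(O[Si](C(C)C)(C(C)C)C(C)C)cc2)[C@@H](CCS(=O)(=O)c2nnnn2-c2ccccc2)C1 | intermediate
14 | all-cis (2R,3R,5R)-5-[4-(triisopropylsilyloxy)benzoyl]-2-[4-(triisopropylsilyloxy)phenyl]-3-[2-(1-phenyl-1H-tetrazol-5-ylsulfonyl)ethyl]tetrahydro-2H-pyran | c1ccccc1-n1nnnc1S(=O)(=O)CC[C@H]1C[C@@H](C(=O)c2ccc(O[Si](C(C)C)(C(C)C)C(C)C)cc2)CO[C@H]1c1ccc(O[Si](C(C)C)(C(C)C)C(C)C)cc1 | intermediate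
15 | all-cis (2R,3R,5R)-5-{(R)-hydroxy[4-(triisopropylsilyloxy)phenyl]methyl}-2-[4-(triisopropylsilyloxy)phenyl]-3-[2-(1-phenyl-1H-tetrazol-5-ylsulfonyl)ethyl]tetrahydro-2H-pyran | c1ccccc1-n1nnnc1S(=O)(=O)CC[C@H]1C[C@@H]([C@@H](O)c2ccc(O[Si](C(C)C)(C(C)C)C(C)C)cc2)CO[C@H]1c1ccc(O[Si](C(C)C)(C(C)C)C(C)C)cc1 | intermediate
16 | 4-(tert-butyldimethylsilyloxy)benzaldehyde | O=Cc1ccc(O[Si](C)(C)C(C)(C)C)cc1 | starting material
17 | all-cis (2R,3S,5R)-3-{(2E)-3-[4-(tert-butyldimethylsilyloxy)phenyl]prop-2-en-1-yl}-5-{(R)-hydroxy[4-(triisopropylsilyloxy)phenyl]methyl}-2-[4-(triisopropylsilyloxy)phenyl]tetrahydro-2H-pyran | CC(C)(C)[Si](C)(C)Oc1ccc(/C=C/C[C@H]2C[C@@H]([C@@H](O)c3ccc(O[Si](C(C)C)(C(C)C)C(C)C)cc3)CO[C@H]2c2ccc(O[Si](C(C)C)(C(C)C)C(C)C)cc2)cc1 | intermediate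
18 | all-cis (2R,3S,5R)-5-[(R)-hydroxy(4-hydroxyphenyl)methyl]-2-(4-hydroxyphenyl)-3-[(2E)-3-(4-hydroxyphenyl)prop-2-en-1-yl]tetrahydro-2H-pyran (CNP0182155.1) | Oc1ccc(/C=C/C[C@H]2C[C@@H]([C@@H](O)c3ccc(O)cc3)CO[C@H]2c2ccc(O)cc2)cc1 | target

Total step count: 12 steps.
Longest linear sequence: 9 steps (steps 3, 4, 6, 7, 8, 9, 10, 11, 12, from 3-butyn-1-ol).

Steps most likely to fail

Step 8. Several processes could defeat it:
- insufficient face selection by the catalyst;
- ionisation to a free 4-silyloxybenzyl cation, which would erode the cis C2/C3 relation;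
- Prins addition of formaldehyde to the styrene;
- self-condensation of 3 or double addition of 3 to 12;
- ring closure through the aroyl instead of the formyl oxygen.

The fallback sets out from 3, 10 and 11 and uses the known non-asymmetric domino Knoevenagel/hetero-Diels–Alder protocol (paraformaldehyde, catalytic ethylenediammonium diacetate, MeCN, 60 °C). Under these nearly neutral conditions the cycloaddition should stay concerted and keep the cis relation. It should give racemic material, that is 13 together with its enantiomer, cis-(2S,3S)-5-[4-(triisopropylsilyloxy)benzoyl]-2-[4-(triisopropylsilyloxy)phenyl]-3-[2-(1-phenyl-1H-tetrazol-5-ylsulfonyl)ethyl]-3,4-dihydro-2H-pyran F1. The two are separated by preparative chromatography on a chiral stationary phase, and the fallback comes back to the route at 13.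

Step 9. Hydrogen delivery to the wrong ring face, sluggish reduction of the push-pull alkene, hydrogenolysis of the benzylic C2–O1 bond or over-reduction of the aryl ketone could intervene. The fallback sets out from 13 and replaces surface hydrogenation by hydride addition followed by protonation. Conjugate hydrosilylation (Et3SiH, catalytic RhCl(PPh3)3, toluene, 50 °C) should give the triethylsilyl enol ether of 14 (mixture of enol ether geometries) F2. Kinetic C-protonation of F2 with AcOH in wet THF at 0 °C, from the face opposite the C2 and C3 groups, should then set C5. The fallback comes back to the route at 14.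

Step 10. Reagent control could be incomplete, because the aryl group and the branched ring carbon differ little in size, and this would leave a mixture of carbinol epimers. The fallback sets out from 14 and gives up asymmetric reduction: NaBH4 with CeCl3·7H2O in MeOH–THF at −40 °C should give 15 together with its (S)-carbinol epimer, all-cis (2R,3R,5R)-5-{(S)-hydroxy[4-(triisopropylsilyloxy)phenyl]methyl}-2-[4-(triisopropylsilyloxy)phenyl]-3-[2-(1-phenyl-1H-tetrazol-5-ylsulfonyl)ethyl]tetrahydro-2H-pyran F3. The diastereomers are separated on silica, and F3 is oxidised back to 14 with IBX (2-iodoxybenzoic acid) in DMSO at rt and recycled. The fallback comes back to the route at 15.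

Further compounds
F1 | step 8 | cis-(2S,3S)-5-[4-(triisopropylsilyloxy)benzoyl]-2-[4-(triisopropylsilyloxy)phenyl]-3-[2-(1-phenyl-1H-tetrazol-5-ylsulfonyl)ethyl]-3,4-dihydro-2H-pyran (enantiomer of 13) | O=C(c1ccc(O[Si](C(C)C)(C(C)C)C(C)C)cc1)C1=CO[C@H](c2ccc(O[Si](C(C)C)(C(C)C)C(C)C)cc2)[C@H](CCS(=O)(=O)c2nnnn2-c2ccccc2)C1
F2 | step 9 | triethylsilyl enol ether of 14, (2R,3R)-5-{[4-(triisopropylsilyloxy)phenyl](triethylsilyloxy)methylidene}-2-[4-(triisopropylsilyloxy)phenyl]-3-[2-(1-phenyl-1H-tetrazol-5-ylsulfonyl)ethyl]tetrahydro-2H-pyran (enol ether geometry not defined) | CC[Si](CC)(CC)OC(c1ccc(O[Si](C(C)C)(C(C)C)C(C)C)cc1)=C1CO[C@@H](c2ccc(O[Si](C(C)C)(C(C)C)C(C)C)cc2)[C@@H](CCS(=O)(=O)c2nnnn2-c2ccccc2)C1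
F3 | step 10 | all-cis (2R,3R,5R)-5-{(S)-hydroxy[4-(triisopropylsilyloxy)phenyl]methyl}-2-[4-(triisopropylsilyloxy)phenyl]-3-[2-(1-phenyl-1H-tetrazol-5-ylsulfonyl)ethyl]tetrahydro-2H-pyran (carbinol epimer of 15) | c1ccccc1-n1nnnc1S(=O)(=O)CC[C@H]1C[C@@H]([C@H](O)c2ccc(O[Si](C(C)C)(C(C)C)C(C)C)cc2)CO[C@H]1c1ccc(O[Si](C(C)C)(C(C)C)C(C)C)cc1
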